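Grey and red were the two runs I had to reckon from before charging east and west.

| flask | substrate | partner | temperature | remark | time |
|---|---|---|---|---|---|
| grey | 0.067 M | 0.18 M | −16 °C | run made earlier |  |
| red | 0.15 M | 0.18 M | −8 °C | run made earlier |  |
| east | 0.10 M | 0.180 M | −5 °C |  | 3.0 h |
| west | 0.10 M | 0.180 M | −20 °C |  | 3.0 h |

| run | time / min | target / % | side product / % | substrate / % | intermediate / % |
|---|---|---|---|---|---|
| grey | 20.0 | 18.4 | 0.5 | 61.1 | 6.4 |
| grey | 40.0 | 35.3 | 1.4 | 40.2 | 4.9 |
| grey | 50.0 | 41.7 | 2.0 | 33.0 | 5.2 |
| grey | 80.0 | 53.5 | 2.6 | 19.7 | 2.5 |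
| grey | 90.0 | 57.5 | 2.7 | 15.7 | 2.2 |
| grey | 120 | 63.0 | 3.6 | 9.8 | 0.9 |
| red | 4.00 | 6.4 | 0.3 | 70.0 | 7.4 |
| red | 8.00 | 14.3 | 1.4 | 53.2 | 8.1 |
| red | 15.0 | 26.9 | 2.8 | 35.8 | 6.8 |
| red | 20.0 | 31.6 | 2.9 | 26.2 | 4.6 |
| red | 30.0 | 39.4 | 4.2 | 16.2 | 3.2 |
| red | 60.0 | 50.1 | 5.2 | 4.7 | 1.1 |

(standard deviation of a reading: 0.5 percentage points)

- which of these there is most of at the end, counted by the substrate in it, east (target / intermediate / side product / substrate)
- which of these there is most of at the end, counted by the substrate in it, west (target / intermediate / side product / substrate)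
- how much there is at the end of the one of these that leads, in percent of the substrate charged: east
- how much there is at the end of the one of these that leads, in percent of the substrate charged: west

I worked with what was left. At its last reading grey held 9.8 % of its substrate and red 4.7 %, and I counted whatever was neither substrate nor target as lost. Lost over target, divided by the molar charge of substrate, I called the loss number. It came to 6.44 L mol⁻¹ in grey and 6.01 L mol⁻¹ in red, though red's charge was 2.24 times grey's. So I took the loss to grow in step with the charge, knowing that the two runs also differ in temperature. Their mean, 6.23 L mol⁻¹, put the selectivity at 0.10 M at 61.6 % of substrate converted.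

The logarithm of charged over left, divided by time, gave an apparent decay constant of 1.16 h⁻¹ in grey and 3.06 h⁻¹ in red. Stepping along the line through those two, logarithmic in temperature and taking no account of their different charges, gave my estimates of 0.716 h⁻¹ for west and 4.40 h⁻¹ for east. For 3.0 h, these estimates left west 11.7 % of its substrate and east <0.001 %. That made target 61.6 % in east and 54.4 % in west.

The weak link was the intermediate, of which grey held 0.9 % and red 1.1 % at their last readings, and I had counted that substrate as lost. I reforged the loss number as substrate found in neither substrate, target nor intermediate, over target plus intermediate, per molar charge. Grey gave 6.14 L mol⁻¹, red 5.74 L mol⁻¹, and the mean was 5.94 L mol⁻¹. My figures became 62.7 % target in east and 55.4 % target plus intermediate in west.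

The forecast named target in east and target in west, with 60 % and 54 %, its east figure lower than mine, and it held that “The missing share of converted substrate is higher when substrate is concentrated”.

East gave 62.8 % of target and west 56.2 %, so the forecast held on all four counts.

    substrate ⇌ intermediate (K = 0.806, k = 0.664 h⁻¹, Ea = 69.0 kJ mol⁻¹, ΔH = −17.0 kJ mol⁻¹)
    partner + intermediate → target (k = 37.5 L mol⁻¹ h⁻¹, Ea = 45.0 kJ mol⁻¹)
    intermediate → side product (k = 0.194 h⁻¹, Ea = 91.0 kJ mol⁻¹)
    2 substrate → self-condensation product (k = 3.08 L mol⁻¹ h⁻¹, Ea = 59.0 kJ mol⁻¹)
    (constants at −20 °C)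

At 3.00 h east stood at self-condensation product 29.6 % and side product 7.54 %, both counted by the substrate in them. Summed over target and divided by the charge, they give 5.91 L mol⁻¹ against my 5.94 L mol⁻¹, which had lumped the two together.

For a neighbour flask, west with 0.040 M of substrate, the loss number gives selectivity 80.8 % and, with my estimate of west's fraction left, 71.3 % target plus intermediate. The flask gave 67.6 % of target and 1.39 % of intermediate, with 13 % of substrate left.

The earlier runs and the new flask stem from a simulated flask with made-up constants; noise was put on by code.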